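**Retrosynthetic overview**
- Target ⇐ its C2 methyl ester (borohydride reduction). The N-methoxy-4-pyridone ring (N1–C2, N1–C8a, C2–C3) is closed last from a 2-acylcyclohexanone, dimethyl oxalate and O-methylhydroxylamine.
- 2-(Methoxyacetyl)-3-octylcyclohexanone ⇐ γ-hydroxy ketone + pentafluorophenyl acrylate: a light-driven deoxygenative radical addition (C6–C7) followed by Claisen closure (C4a–C8a) builds the carbocycle.
- γ-Hydroxy ketone ⇐ cyclopropane-fused lactone: copper-catalysed heptyl Grignard opening (octyl chain), enolate C-acylation (C4–C4a), two decarboxylations.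
- Cyclopropane-fused lactone ⇐ (S)-epichlorohydrin + di-tert-butyl malonate; this bought stereocentre becomes C5 and is never a reactive site afterwards.
- Ring order: cyclopropane/butyrolactone (temporary) → cyclohexanone → pyridone.

Assumption: the seven building blocks marked as starting materials (including heptylmagnesium bromide solution, the N-aryl benzoxazolium salt and pentafluorophenyl acrylate) are bought, and (S)-epichlorohydrin is used at ≥99% ee.

**Step 1**
Reactants: 1 (S)-epichlorohydrin; 2 di-tert-butyl malonate
Product: 3 tert-butyl (1S,5S)-2-oxo-3-oxabicyclo[3.1.0]hexane-1-carboxylate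
Conditions: KOtBu (1.05 equiv), t-BuOH, 25 → 75 °C, 16 h
Reagents that add atoms: none
Why: Malonate–epichlorohydrin cyclopropanation (epoxide opening at CH2, epoxide re-closure with loss of chloride, intramolecular 3-exo-tet alkylation, lactonisation), in which the bought stereocentre is inverted once in the cyclopropane-forming SN2 step and becomes C5 of 3, while C1 is fixed by the obligatory cis ring fusion (a few percent ee can be lost through direct chloride displacement).

**Step 2**
Reactants: 3 tert-butyl (1S,5S)-2-oxo-3-oxabicyclo[3.1.0]hexane-1-carboxylate; 4 heptylmagnesium bromide; 5 methoxyacetyl chloride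
Product: 7 tert-butyl (3S,4S)-3-(methoxyacetyl)-4-octyl-2-oxooxolane-3-carboxylate, via magnesium enolate 6 (not isolated)
Conditions: CuI (10 mol%), THF, −30 °C, 1 h (1.2 equiv of 4); then 5 (1.6 equiv), −30 → 0 °C, 2 h
Reagents that add atoms: none
Why: Copper-catalysed homoconjugate addition of the Grignard reagent opens the doubly activated cyclopropane at its unsubstituted CH2 (SN2-type, the stereocentre is not touched), and the chelated magnesium malonate-type enolate 6 is then C-acylated (Claisen-type acylation) on the face anti to the new octyl group, which sets the short-lived C3 centre.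

**Step 3**
Reactants: 7 tert-butyl (3S,4S)-3-(methoxyacetyl)-4-octyl-2-oxooxolane-3-carboxylate
Product: 9 (4S)-4-(hydroxymethyl)-1-methoxydodecan-2-one, via acyl lactone 8 (not isolated)
Conditions: CF3CO2H/CH2Cl2 (1:1), 25 °C, 3 h; evaporate; then 1 M H2SO4/1,4-dioxane (1:1), 90 °C, 4 h
Reagents that add atoms: none
Why: Acidolysis of the tert-butyl ester and loss of CO2 from the acylmalonic acid give the enolisable acyl lactone 8, whose acid hydrolysis and second β-keto acid decarboxylation (the classical acetylbutyrolactone to hydroxy ketone cleavage) give 9, the stereocentre being β to every carbonyl group and unable to epimerise.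

**Step 4**
Reactants: 9 (4S)-4-(hydroxymethyl)-1-methoxydodecan-2-one; 10 5,7-di-tert-butyl-3-phenyl-1,3-benzoxazol-3-ium tetrafluoroborate; 11 pentafluorophenyl acrylate
Product: 14 (3R)-2-(methoxyacetyl)-3-octylcyclohexan-1-one, via benzoxazoline adduct 12 (not isolated), via pentafluorophenyl keto ester 13 (not isolated)
Conditions: 10 (1.15 equiv), pyridine (1.2 equiv), MTBE, 25 °C, 20 min, filter; then 11 (3 equiv), [Ir(dF(CF3)ppy)2(dtbbpy)]PF6 (1 mol%), 2,6-lutidine (1 equiv), MeCN, 450 nm LEDs, 25 °C, 6 h; evaporate volatiles; then MgBr2·OEt2 (2.5 equiv), iPr2NEt (3.5 equiv), CH2Cl2, 0 → 25 °C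
Reagents that add atoms: none
Why: Proposed new method: a one-flask deoxygenative radical (4+2) annulation in which the excited trivalent iridium photocatalyst oxidises benzoxazoline adduct 12, loss of a proton and β-scission expel the benzoxazolone and leave the primary C6 radical (the neighbouring stereocentre is never a radical site and keeps its configuration), Giese addition to the electron-poor aryl acrylate forms C6–C7, the α-acyl radical is reduced by the divalent iridium species and protonated to active ester 13, and magnesium-mediated soft enolisation of the chelating α-methoxy ketone then closes C4a–C8a by intramolecular Claisen acylation (only the C4a enolate can reach the ester through a six-membered transition state and the chelated β-diketonate is the thermodynamic sink); the closest known reactions are the photoredox deoxygenative conjugate addition of benzoxazolium-activated alcohols to alkyl acrylates and the MgBr2-mediated acylation of ketones with pentafluorophenyl esters, which have not been merged into a ring-forming sequence or run on a keto alcohol with an aryl acrylate.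

**Step 5**
Reactants: 14 (3R)-2-(methoxyacetyl)-3-octylcyclohexan-1-one; 15 dimethyl oxalate; 16 O-methylhydroxylamine hydrochloride
Product: 18 methyl (5R)-1,3-dimethoxy-5-octyl-4-oxo-1,4,5,6,7,8-hexahydroquinoline-2-carboxylate, via triketo ester 17 (not isolated)
Conditions: NaOMe (2.5 equiv), MeOH/THF, 0 → 50 °C, 6 h (1.5 equiv of 15); then 16 (3 equiv), 65 °C, 12 h
Reagents that add atoms: none
Why: Claisen condensation with the oxalate occurs at the more acidic methoxy-bearing CH2 (an adduct at the ring CH2 cannot cyclise and reverts), and O-methylhydroxylamine then condenses with the 1,3,5-tricarbonyl array, for which the six-membered N-methoxy-4-pyridone is the only possible ring (chelidamic-type pyridone synthesis), while C5 is not enolisable and keeps its configuration.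

**Step 6**
Reactants: 18 methyl (5R)-1,3-dimethoxy-5-octyl-4-oxo-1,4,5,6,7,8-hexahydroquinoline-2-carboxylate
Product: 19 (5R)-2-(hydroxymethyl)-1,3-dimethoxy-5-octyl-5,6,7,8-tetrahydroquinolin-4(1H)-one
Conditions: NaBH4 (3 equiv), MeOH, 0 → 25 °C, 2 h
Reagents that add atoms: none
Why: Borohydride reduction of the electron-poor heteroaryl ester (activated by the ring nitrogen and the vinylogous carbonyl) gives the primary alcohol chemoselectively, the vinylogous amide carbonyl and the N–O bond being inert to NaBH4.

**Compound list**
1 | (S)-epichlorohydrin | ClC[C@@H]1CO1 | starting material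
2 | di-tert-butyl malonate | CC(C)(C)OC(=O)CC(=O)OC(C)(C)C | starting material
3 | tert-butyl (1S,5S)-2-oxo-3-oxabicyclo[3.1.0]hexane-1-carboxylate | O=C1OC[C@H]2C[C@@]12C(=O)OC(C)(C)C | intermediate
4 | heptylmagnesium bromide | CCCCCCC[Mg]Br | starting material
5 | methoxyacetyl chloride | COCC(=O)Cl | starting material
6 | bromomagnesium enolate of tert-butyl (4S)-4-octyl-2-oxooxolane-3-carboxylate | CCCCCCCC[C@@H]1COC(O[Mg]Br)=C1C(=O)OC(C)(C)C | intermediate
7 | tert-butyl (3S,4S)-3-(methoxyacetyl)-4-octyl-2-oxooxolane-3-carboxylate (acyl trans to octyl; the C3 epimer is equally usable) | CCCCCCCC[C@@H]1COC(=O)[C@]1(C(=O)COC)C(=O)OC(C)(C)C | intermediate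
8 | (4S)-3-(methoxyacetyl)-4-octyloxolan-2-one (C3 epimers and enol) | CCCCCCCC[C@@H]1COC(=O)C1C(=O)COC | intermediate
9 | (4S)-4-(hydroxymethyl)-1-methoxydodecan-2-one | CCCCCCCC[C@@H](CC(=O)COC)CO | intermediate
10 | 5,7-di-tert-butyl-3-phenyl-1,3-benzoxazol-3-ium tetrafluoroborate | CC(C)(C)c1cc(C(C)(C)C)c2oc[n+](-c3ccccc3)c2c1.F[B-](F)(F)F | starting material
11 | pentafluorophenyl acrylate | C=CC(=O)Oc1c(F)c(F)c(F)c(F)c1F | starting material
12 | (4S)-4-{[(5,7-di-tert-butyl-3-phenyl-2,3-dihydro-1,3-benzoxazol-2-yl)oxy]methyl}-1-methoxydodecan-2-one (both configurations at the aminal carbon) | CCCCCCCC[C@@H](CC(=O)COC)COC1Oc2c(C(C)(C)C)cc(C(C)(C)C)cc2N1c1ccccc1 | intermediate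
13 | pentafluorophenyl (5R)-8-methoxy-5-octyl-7-oxooctanoate | CCCCCCCC[C@@H](CC(=O)COC)CCCC(=O)Oc1c(F)c(F)c(F)c(F)c1F | intermediate
14 | (3R)-2-(methoxyacetyl)-3-octylcyclohexan-1-one (C2 epimers and enol) | CCCCCCCC[C@@H]1CCCC(=O)C1C(=O)COC | intermediate
15 | dimethyl oxalate | COC(=O)C(=O)OC | starting material
16 | O-methylhydroxylamine hydrochloride | CON.Cl | starting material
17 | methyl 3-methoxy-4-[(2R)-2-octyl-6-oxocyclohexyl]-2,4-dioxobutanoate (present as its sodium enolate) | CCCCCCCC[C@@H]1CCCC(=O)C1C(=O)C(OC)C(=O)C(=O)OC | intermediate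
18 | methyl (5R)-1,3-dimethoxy-5-octyl-4-oxo-1,4,5,6,7,8-hexahydroquinoline-2-carboxylate | CCCCCCCC[C@@H]1CCCc2c1c(=O)c(OC)c(C(=O)OC)n2OC | intermediate
19 | (5R)-2-(hydroxymethyl)-1,3-dimethoxy-5-octyl-5,6,7,8-tetrahydroquinolin-4(1H)-one | CCCCCCCC[C@@H]1CCCc2c1c(=O)c(OC)c(CO)n2OC | target

**Step count**
Total steps: 6. Longest linear sequence: 6 (fully linear from (S)-epichlorohydrin).

**Three steps most likely to fail**

Step 4 (the proposed new annulation). Likely failure modes are activation of the minor cyclic hemiketal form of 9 instead of its primary alcohol, 1,5-hydrogen transfer from the methoxy-bearing CH2 to the C6 radical, loss of the active ester to nucleophiles during irradiation, and Michael addition of the product diketonate to leftover acrylate. The fallback uses only known reactions and sets out from 9. Appel iodination (I2, PPh3, imidazole, CH2Cl2, 0 °C) gives (4S)-4-(iodomethyl)-1-methoxydodecan-2-one F1. A light-driven silyl-radical Giese addition to methyl acrylate ((Me3Si)3SiH, [Ir(dF(CF3)ppy)2(dtbbpy)]PF6, blue LEDs, MeCN) gives methyl (5R)-8-methoxy-5-octyl-7-oxooctanoate F2. Intramolecular Claisen condensation of the ketone enolate onto the methyl ester (NaOMe, MeOH/THF, 50 °C) then gives the diketone, and the route is rejoined at 14.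

Step 2 (ring opening with in-flask acylation). The enolate carbon is flanked by the octyl-bearing carbon and the tert-butyl ester, so O-acylation or no acylation is possible. The fallback sets out from 3. The same CuI-catalysed addition of 4 is quenched with aqueous NH4Cl to give tert-butyl (4S)-4-octyl-2-oxooxolane-3-carboxylate F3. CF3CO2H followed by heating in toluene removes the ester as isobutene and CO2 and gives (4S)-4-octyloxolan-2-one F4. Methoxymethyllithium (from Bu3SnCH2OMe and n-BuLi, THF, −78 °C) is then added once to the lactone carbonyl, and the resulting lactol opens to the hydroxy ketone. This nucleophilic acyl substitution replaces the enolate acylation, and the route is rejoined at 9.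

Step 5 (one-pot oxalylation and N-methoxypyridone formation). O-Methylhydroxylamine is a weak nucleophile and may stop at an oxime ether of the keto ester. The fallback sets out from 14. The same Claisen condensation with 15 is followed by HCl/MeOH at reflux, which cyclises 17 to methyl (5R)-3-methoxy-5-octyl-4-oxo-5,6,7,8-tetrahydro-4H-chromene-2-carboxylate F5. The more nucleophilic NH2OH·HCl in pyridine/EtOH at 80 °C exchanges the ring oxygen to give methyl (5R)-1-hydroxy-3-methoxy-5-octyl-4-oxo-1,4,5,6,7,8-hexahydroquinoline-2-carboxylate F6. O-Methylation of the N-hydroxy group (MeI, K2CO3, DMF, 25 °C) then rejoins the route at 18.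

**Further compounds**
F1 | step 4 | (4S)-4-(iodomethyl)-1-methoxydodecan-2-one | CCCCCCCC[C@@H](CC(=O)COC)CI
F2 | step 4 | methyl (5R)-8-methoxy-5-octyl-7-oxooctanoate | CCCCCCCC[C@@H](CC(=O)COC)CCCC(=O)OC
F3 | step 2 | tert-butyl (4S)-4-octyl-2-oxooxolane-3-carboxylate | CCCCCCCC[C@@H]1COC(=O)C1C(=O)OC(C)(C)C
F4 | step 2 | (4S)-4-octyloxolan-2-one | CCCCCCCC[C@@H]1COC(=O)C1
F5 | step 5 | methyl (5R)-3-methoxy-5-octyl-4-oxo-5,6,7,8-tetrahydro-4H-chromene-2-carboxylate | CCCCCCCC[C@@H]1CCCc2c1c(=O)c(OC)c(C(=O)OC)o2
F6 | step 5 | methyl (5R)-1-hydroxy-3-methoxy-5-octyl-4-oxo-1,4,5,6,7,8-hexahydroquinoline-2-carboxylate | CCCCCCCC[C@@H]1CCCc2c1c(=O)c(OC)c(C(=O)OC)n2O
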